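In the south-west run, target cannot be coming straight from the crystals: at 15.0 min the solid substrate has lost 4.50%, while target stands at 0%. Solid lost minus target is a dissolved pool, and the flask is read through it.

| flask | solid substrate | partner | free catalyst | impurity | remark | time |
|---|---|---|---|---|---|---|
| south-west | 0.25 M | 0.45 M | 0.25 mM | 0.36 mM | run made earlier |  |
| south-east | 0.25 M | 0.72 M | 0.25 mM | 0.36 mM | run made earlier |  |
| north-west | 0.25 M | 0.325 M | 0.25 mM | 0.54 mM | run made earlier |  |
| flask | 0.25 M | 0.325 M | 0.25 mM | 0.36 mM |  | 3.0 h |

| run | time / min | target / % | solid substrate / % |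
|---|---|---|---|
| south-west | 15.0 | 0 | 95.5 |
| south-west | 40.0 | 1.8 | 90.1 |
| south-west | 80.0 | 5.2 | 84.3 |
| south-west | 120 | 8.6 | 79.6 |
| south-east | 8.00 | 0.1 | 97.4 |
| south-east | 20.0 | 0.2 | 94.7 |
| south-east | 50.0 | 2.8 | 87.7 |
| south-east | 120 | 9.1 | 79.4 |
| north-west | 25.0 | 1.2 | 92.9 |
| north-west | 50.0 | 2.3 | 89.1 |
| north-west | 80.0 | 4.3 | 84.8 |
| north-west | 120 | 7.1 | 80.4 |

(scatter of a reading: 0.3 percentage points)

1. amount of target in percent of the solid substrate charged, at 20 min, 1.0 h and 3.0 h

- given per volume of solution although it is solid: solid substrate
- at the start none of the solid substrate is in solution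

The runs give a ladder of times, all read from the south-west run. First comes the delay of target: a line through its last two readings reaches zero at 18.8 min. Next comes the filling. The pool stands at 11.8% at 120 min, and the opening loss of solid supplies that amount in 39.3 min, a span longer than the delay. The pool divided by the late rate of target gives 139 min. This is the turnover time of the dissolved pool. It is longer than the filling time, so in the south-west run the pool fills first and target then climbs along a line.

Between the south-west and south-east runs [partner] shows little: at 0.72 M rather than 0.45 M, the south-east run ends 0.5 percentage points higher at 120 min, against a scatter of 0.3 points. My own reckoning therefore keeps the south-west line for the flask, which has the same [impurity]. It gives 0.100%, 3.50% and 13.7%. That line comes from a run with more partner, and its last reading stands at 120 min, so its number for 3.0 h is an extrapolation.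

The forecast gives 0.4%, 3.3% and 12.5%, from a rate “lying between the north-west and south-west runs”, and stands lower at 3.0 h than my line.

The flask gives 0.609%, 3.42% and 11.2%.

    partner + free catalyst → catalyst intermediate A (k = 1.50 L mol⁻¹ s⁻¹)
    catalyst intermediate A ⇌ by-product + catalyst intermediate B (K = 0.120 M, k = 2.20 s⁻¹)
    catalyst intermediate B → catalyst intermediate C (k = 0.400 s⁻¹)
    starting material + catalyst intermediate C → catalyst intermediate D (k = 0.790 L mol⁻¹ s⁻¹)
    catalyst intermediate D ⇌ free catalyst + target (K = 0.450 M, k = 17.0 s⁻¹)
    free catalyst + impurity → spent catalyst (k = 9.40 L mol⁻¹ s⁻¹)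
    solid substrate ⇌ starting material, rate k7*(cs7 - [starting material]) while solid is left; crystals form when [starting material] > cs7 (solubility = 41.0 mM, k = 3.40 × 10⁻⁴ s⁻¹)
    2 starting material → homo dimer (k = 2.90 × 10⁻⁴ L mol⁻¹ s⁻¹)

In the flask, starting material, the dissolved pool, stands at 10.6% at 1.50 h, and target's gain over the preceding half hour makes the turnover time 140 min; at 3.00 h starting material stands at 12.6%, and target's gain since 1.50 h makes that time 206 min, longer, while catalyst intermediate C, the resting state, falls from 57.8% to 33.0% of the catalyst and spent catalyst rises from 35.6% to 62.1%. The north-west run, with [impurity] at 0.54 mM and [partner] at 0.325 M, gives as a reading from its last points a turnover time of 179 min, longer than the south-west 139 min.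

The readings were generated by integration from invented constants, and the scatter is random.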